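The chroman is cut at O1–C8a and C4–C4a. The feature exploited is that the ring-fusion carbons C8a and C4a are neighbours on the benzene ring and are bridged by the chain O1–C2(CH3)2–C3H(OH)–C4H2, which maps atom for atom onto a 2,3-epoxy tertiary alcohol. In one operation the alkoxide of (R)-2-(oxiran-2-yl)propan-2-ol is O-arylated by a 3-chloroaryne and the aryl anion so formed opens the epoxide at CH2, closing the dihydropyran ring while the carbinol centre is carried over intact. The aryne precursor is an ortho-silyl aryl triflate bearing chlorine beside silicon and a dioxolane-masked aldehyde para to oxygen. The derived benzyl bromide later alkylates a butenolide ester enolate.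

Key step: step 6

Remark on stereochemistry: CIP analysis of the target gives (S) at the butenolide quaternary carbon and (3R) at the chroman carbinol; the C–O bond at the epoxide methine is never broken, so methyl (R)-glycidate leads to the (3R) carbinol.
Remark on design: the phenol is carbamoylated before the aldehyde is masked (acetals of free 4-hydroxybenzaldehydes are labile); an N-isopropyl carbamate is used so that it can be exchanged for triflate under mild base; the aryne is released in THF without acetonitrile or free alcohol; the secondary alcohol is carried as a benzyl ether so that one hydrogenolysis ends the synthesis.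
Assumption: the cinchonidine-derived phase-transfer catalyst is taken to favour the (S) centre in step 16; if the opposite sense is found, its cinchonine-derived pseudoenantiomer is used in the same step.

Step 1
Reactants: 1 2-chloro-4-hydroxybenzaldehyde
Product: 2 3-chloro-4-formylphenyl isopropylcarbamate
Conditions: i-PrNCO, Et3N (cat.), CH2Cl2, rt
Reagents that add atoms: isopropyl isocyanate, CC(C)N=C=O
Why: Base-catalysed carbamoylation of the acidic phenol by the isocyanate installs the ortho-directing group and leaves the aldehyde untouched.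

Step 2
Reactants: 2 3-chloro-4-formylphenyl isopropylcarbamate
Product: 3 3-chloro-4-(1,3-dioxolan-2-yl)phenyl isopropylcarbamate
Conditions: ethylene glycol, HC(OEt)3, p-TsOH·H2O (cat.), CH2Cl2, rt
Reagents that add atoms: ethylene glycol, OCCO
Why: Acid-catalysed acetalisation with orthoformate as water scavenger should be easy for this electron-poor benzaldehyde, and the aryl carbamate tolerates mild acid at room temperature.

Step 3
Reactants: 3 3-chloro-4-(1,3-dioxolan-2-yl)phenyl isopropylcarbamate
Product: 7 3-chloro-4-(1,3-dioxolan-2-yl)-2-(trimethylsilyl)phenyl isopropylcarbamate, via N-silyl carbamate 4 (not isolated), via aryllithium 5 (not isolated), via N-silyl C-silyl carbamate 6 (not isolated)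
Conditions: TBSOTf, TMEDA, Et2O, 0 °C → rt; n-BuLi, TMEDA, −78 °C; TMSCl, −78 °C → rt; aq. NH4Cl/MeOH work-up
Reagents that add atoms: chlorotrimethylsilane, C[Si](C)(C)Cl; tert-butyldimethylsilyl triflate, CC(C)(C)[Si](C)(C)OS(=O)(=O)C(F)(F)F (its silicon is present in 4–6 only)
Why: Directed ortho-metalation: after in situ N-silylation, the carbamate oxygen and the chlorine jointly acidify the hydrogen between them, n-BuLi/TMEDA removes it at −78 °C (below the temperature at which an ortho-chloro aryllithium loses LiCl), TMSCl traps the anion and the N–Si bond is hydrolysed on work-up.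

Step 4
Reactants: 7 3-chloro-4-(1,3-dioxolan-2-yl)-2-(trimethylsilyl)phenyl isopropylcarbamate
Product: 9 3-chloro-4-(1,3-dioxolan-2-yl)-2-(trimethylsilyl)phenyl trifluoromethanesulfonate, via silyl phenol 8 (not isolated)
Conditions: DBU, Et2NH, MeCN, 40 °C; then PhNTf2, rt
Reagents that add atoms: N-phenylbis(trifluoromethanesulfonimide), O=S(=O)(N(c1ccccc1)S(=O)(=O)C(F)(F)F)C(F)(F)F
Why: E1cB cleavage of the N–H carbamate (the expelled isocyanate is trapped by Et2NH as a urea) releases the phenoxide, which is triflated in the same pot, so the acetal and the C–Si bond never meet acid.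

Step 5
Reactants: 10 methyl (R)-glycidate
Product: 12 (R)-2-(oxiran-2-yl)propan-2-ol, via methyl ketone 11 (not isolated)
Conditions: MeMgCl (2.2 equiv), THF, −78 → −40 °C; aq. NH4Cl at −40 °C
Reagents that add atoms: methylmagnesium chloride, C[Mg]Cl
Why: Double Grignard addition to the ester is faster than epoxide opening at low temperature, and the stereocentre takes no part, so it is carried over as (R).

Step 6
Reactants: 9 3-chloro-4-(1,3-dioxolan-2-yl)-2-(trimethylsilyl)phenyl trifluoromethanesulfonate, 12 (R)-2-(oxiran-2-yl)propan-2-ol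
Product: 16 (3R)-5-chloro-6-(1,3-dioxolan-2-yl)-2,2-dimethylchroman-3-ol, via sodium alkoxide 13 (not isolated), via chloroaryne 14 (not isolated), via arylsodium 15 (not isolated)
Conditions: 12 (2 equiv), NaH, THF, 0 °C; then KF, 18-crown-6, slow addition of 9, THF, 0 °C → rt; then H2O
Reagents that add atoms: none
Why: Proposed new method: fluoride removes the trimethylsilyl group of 9 and triflate departs to give chloroaryne 14; the preformed sodium alkoxide 13 adds to the aryne carbon remote from chlorine (the former C–OTf carbon, later C8a), which places the carbanion of 15 on the carbon beside chlorine (later C4a), and this carbanion attacks the tethered epoxide at its CH2 from the backside to make C4–C4a. The closest known reaction types are aryne annulations in which an oxygen nucleophile adds and the aryl anion is then captured by a tethered electrophile (xanthones from salicylates), the insertion of arynes into the C–O bond of epoxides, and Parham-type cyclisations of aryl anions onto epoxides. The dihydropyran ring closes in the 6-endo-tet mode of epoxide opening; the 5-exo alternative would need an SN2 attack on a secondary carbon flanked by the quaternary CMe2 centre, a neopentyl-like situation that should be far slower. No stereocentre is created: the C–O bond at the epoxide methine is not broken, so the (R) centre of 12 is carried unchanged into the (3R) carbinol of 16. The regioselectivity needed in the O-arylation is secured by the inductively withdrawing chlorine, which distorts the aryne so that nucleophiles attack the distal carbon and the charge develops next to it. THF as solvent, a hydride-derived alkoxide and the absence of acetonitrile or free alcohol keep proton donors away from 15, while the sodium counter-ion, the low temperature and the short lifetime of 13 are meant to hold back Payne isomerisation of 13 and loss of chloride from 15.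

Step 7
Reactants: 16 (3R)-5-chloro-6-(1,3-dioxolan-2-yl)-2,2-dimethylchroman-3-ol
Product: 17 (3R)-3-(benzyloxy)-5-chloro-6-(1,3-dioxolan-2-yl)-2,2-dimethylchroman
Conditions: NaH, BnBr, Bu4NI (cat.), DMF, 0 °C → rt
Reagents that add atoms: benzyl bromide, BrCc1ccccc1
Why: Williamson etherification of the secondary alkoxide; aryl chloride and acetal are inert to base, and the C3–O bond is not broken, so the configuration is kept.

Step 8
Reactants: 17 (3R)-3-(benzyloxy)-5-chloro-6-(1,3-dioxolan-2-yl)-2,2-dimethylchroman
Product: 18 (3R)-3-(benzyloxy)-6-(1,3-dioxolan-2-yl)-2,2-dimethylchroman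
Conditions: chloro(allyl)[1,3-bis(2,6-diisopropylphenyl)imidazol-2-ylidene]palladium (2 mol %), NaOt-Bu, i-PrOH, 60 °C
Reagents that add atoms: none
Why: Palladium-catalysed transfer hydrodechlorination (oxidative addition of the hindered aryl chloride to the zerovalent palladium–carbene complex, chloride/isopropoxide exchange, β-hydride elimination, C–H reductive elimination); without H2 or acid the benzyl ether and the acetal should survive.

Step 9
Reactants: 18 (3R)-3-(benzyloxy)-6-(1,3-dioxolan-2-yl)-2,2-dimethylchroman
Product: 20 [(3R)-3-(benzyloxy)-2,2-dimethylchroman-6-yl]methanol, via aldehyde 19 (not isolated)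
Conditions: 1 M HCl (cat.), THF/H2O, rt; then NaBH4, MeOH, 0 °C
Reagents that add atoms: water, O
Why: Acid-catalysed acetal hydrolysis (fast for this para-alkoxy aryl acetal) followed in the same flask by borohydride reduction of the aldehyde; benzyl ether and chroman ether are stable to both.

Step 10
Reactants: 20 [(3R)-3-(benzyloxy)-2,2-dimethylchroman-6-yl]methanol
Product: 21 (3R)-3-(benzyloxy)-6-(bromomethyl)-2,2-dimethylchroman
Conditions: CBr4, PPh3, CH2Cl2, 0 °C; used at once
Reagents that add atoms: carbon tetrabromide, BrC(Br)(Br)Br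
Why: Appel reaction converts the primary benzylic alcohol to the bromide under neutral conditions that spare the benzyl ether; the para-alkoxybenzyl bromide is reactive and is therefore not stored.

Step 11
Reactants: 22 3,4-bis(benzyloxy)benzaldehyde
Product: 23 (Z)-5-[3,4-bis(benzyloxy)benzylidene]imidazolidine-2,4-dione
Conditions: hydantoin, ethanolamine, EtOH/H2O, 90 °C
Reagents that add atoms: hydantoin (imidazolidine-2,4-dione), O=C1CNC(=O)N1
Why: Knoevenagel-type condensation of the acidic methylene of hydantoin with the aldehyde, driven by precipitation of the conjugated product; the double-bond geometry is of no consequence.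

Step 12
Reactants: 23 (Z)-5-[3,4-bis(benzyloxy)benzylidene]imidazolidine-2,4-dione
Product: 24 3-[3,4-bis(benzyloxy)phenyl]-2-oxopropanoic acid
Conditions: 20% aq. NaOH, reflux, N2; then conc. HCl, 0 °C
Reagents that add atoms: water, O
Why: Alkaline hydrolysis of the hydantoin to the dehydroamino acid and of its enamine to the α-keto acid is the classical arylpyruvic acid synthesis, and base leaves the benzyl ethers untouched.

Step 13
Reactants: 24 3-[3,4-bis(benzyloxy)phenyl]-2-oxopropanoic acid
Product: 25 methyl 3-[3,4-bis(benzyloxy)phenyl]-2-oxopropanoate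
Conditions: MeOH, H2SO4 (cat.), 40 °C
Reagents that add atoms: methanol, CO
Why: Fischer esterification of the activated α-keto acid; no base is present, so the ester cannot self-condense.

Step 14
Reactants: 25 methyl 3-[3,4-bis(benzyloxy)phenyl]-2-oxopropanoate
Product: 27 methyl 3-[3,4-bis(benzyloxy)phenyl]-4-hydroxy-5-oxo-2,5-dihydrofuran-2-carboxylate (racemic), via aldol adduct 26 (not isolated)
Conditions: methyl 2-hydroxy-2-methoxyacetate (1.5 equiv), Et3N, THF, 0 °C → rt; 1 M HCl work-up
Reagents that add atoms: methyl glyoxylate (delivered from its methyl hemiacetal, methyl 2-hydroxy-2-methoxyacetate, COC(O)C(=O)OC), COC(=O)C=O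
Why: Cross-aldol addition of the amine-generated arylpyruvate enolate to the far more electrophilic glyoxylate aldehyde, then 5-exo-trig lactonisation of the new alkoxide onto the adjacent ester and enolisation (isotetronic acid synthesis); the new stereocentre is later planarised, so its configuration is irrelevant.

Step 15
Reactants: 27 methyl 3-[3,4-bis(benzyloxy)phenyl]-4-hydroxy-5-oxo-2,5-dihydrofuran-2-carboxylate
Product: 28 methyl 3-[3,4-bis(benzyloxy)phenyl]-4-methoxy-5-oxo-2,5-dihydrofuran-2-carboxylate (racemic)
Conditions: TMSCHN2, MeOH/toluene, 0 °C → rt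
Reagents that add atoms: (trimethylsilyl)diazomethane, C[Si](C)(C)C=[N+]=[N-]
Why: O-Methylation of the acidic enol by the diazoalkane proceeds without base, so the acidic ring C2–H is not alkylated.

Step 16
Reactants: 21 (3R)-3-(benzyloxy)-6-(bromomethyl)-2,2-dimethylchroman, 28 methyl 3-[3,4-bis(benzyloxy)phenyl]-4-methoxy-5-oxo-2,5-dihydrofuran-2-carboxylate
Product: 29 methyl (2S)-2-{[(3R)-3-(benzyloxy)-2,2-dimethylchroman-6-yl]methyl}-3-[3,4-bis(benzyloxy)phenyl]-4-methoxy-5-oxo-2,5-dihydrofuran-2-carboxylate
Conditions: O-allyl-N-(9-anthracenylmethyl)cinchonidinium bromide (10 mol %), Cs2CO3 (solid), toluene/CH2Cl2, −20 °C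
Reagents that add atoms: none
Why: Asymmetric phase-transfer alkylation: the ring C2–H (ester α-carbon and γ-position of the butenolide) is removed at the carbonate surface, the chiral ammonium ion pairs with the planar 2-oxyfuran enolate and is expected to shield one face so that the benzyl bromide adds to the ester-bearing carbon from the other face and sets the (S) quaternary centre; attack there keeps the conjugated butenolide.

Step 17
Reactants: 29 methyl (2S)-2-{[(3R)-3-(benzyloxy)-2,2-dimethylchroman-6-yl]methyl}-3-[3,4-bis(benzyloxy)phenyl]-4-methoxy-5-oxo-2,5-dihydrofuran-2-carboxylate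
Product: 30 methyl (2S)-3-(3,4-dihydroxyphenyl)-2-{[(3R)-3-hydroxy-2,2-dimethylchroman-6-yl]methyl}-4-methoxy-5-oxo-2,5-dihydrofuran-2-carboxylate (CNP0289675.1)
Conditions: H2 (1 atm), 10% Pd/C, EtOAc/MeOH, rt
Reagents that add atoms: none
Why: Hydrogenolysis removes the two aryl benzyl ethers and the secondary alkyl benzyl ether in one operation; the tetrasubstituted, conjugated enol-ether alkene is too hindered to be reduced at balloon pressure and no stereocentre is touched.

Compound list
1 | 2-chloro-4-hydroxybenzaldehyde | O=Cc1ccc(O)cc1Cl | starting material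
2 | 3-chloro-4-formylphenyl isopropylcarbamate | CC(C)NC(=O)Oc1ccc(C=O)c(Cl)c1 | intermediate
3 | 3-chloro-4-(1,3-dioxolan-2-yl)phenyl isopropylcarbamate | CC(C)NC(=O)Oc1ccc(C2OCCO2)c(Cl)c1 | intermediate
4 | 3-chloro-4-(1,3-dioxolan-2-yl)phenyl N-(tert-butyldimethylsilyl)-N-isopropylcarbamate | CC(C)N(C(=O)Oc1ccc(C2OCCO2)c(Cl)c1)[Si](C)(C)C(C)(C)C | intermediate
5 | 2-lithio derivative of 4 (lithium on the ring carbon between O and Cl) | [Li]c1c(Cl)c(C2OCCO2)ccc1OC(=O)N(C(C)C)[Si](C)(C)C(C)(C)C | intermediate
6 | 3-chloro-4-(1,3-dioxolan-2-yl)-2-(trimethylsilyl)phenyl N-(tert-butyldimethylsilyl)-N-isopropylcarbamate | CC(C)N(C(=O)Oc1ccc(C2OCCO2)c(Cl)c1[Si](C)(C)C)[Si](C)(C)C(C)(C)C | intermediate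
7 | 3-chloro-4-(1,3-dioxolan-2-yl)-2-(trimethylsilyl)phenyl isopropylcarbamate | CC(C)NC(=O)Oc1ccc(C2OCCO2)c(Cl)c1[Si](C)(C)C | intermediate
8 | 3-chloro-4-(1,3-dioxolan-2-yl)-2-(trimethylsilyl)phenol | Oc1ccc(C2OCCO2)c(Cl)c1[Si](C)(C)C | intermediate
9 | 3-chloro-4-(1,3-dioxolan-2-yl)-2-(trimethylsilyl)phenyl trifluoromethanesulfonate | FC(F)(F)S(=O)(=O)Oc1ccc(C2OCCO2)c(Cl)c1[Si](C)(C)C | intermediate
10 | methyl (R)-glycidate (methyl (2R)-oxirane-2-carboxylate) | COC(=O)[C@H]1CO1 | starting material
11 | 1-[(2R)-oxiran-2-yl]ethan-1-one | CC(=O)[C@H]1CO1 | intermediate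
12 | (R)-2-(oxiran-2-yl)propan-2-ol | CC(C)(O)[C@H]1CO1 | intermediate
13 | sodium 2-[(2R)-oxiran-2-yl]propan-2-olate | CC(C)([O-])[C@H]1CO1.[Na+] | intermediate
14 | 3-chloro-4-(1,3-dioxolan-2-yl)-1,2-didehydrobenzene (chlorine beside the triple bond) | ClC1=C(C2OCCO2)C=CC#C1 | intermediate
15 | 2-chloro-3-(1,3-dioxolan-2-yl)-6-{[2-((2R)-oxiran-2-yl)propan-2-yl]oxy}phenylsodium | [Na]c1c(Cl)c(C2OCCO2)ccc1OC(C)(C)[C@H]1CO1 | intermediate
16 | (3R)-5-chloro-6-(1,3-dioxolan-2-yl)-2,2-dimethylchroman-3-ol | Clc1c(C2OCCO2)ccc2c1C[C@@H](O)C(C)(C)O2 | intermediate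
17 | (3R)-3-(benzyloxy)-5-chloro-6-(1,3-dioxolan-2-yl)-2,2-dimethylchroman | Clc1c(C2OCCO2)ccc2c1C[C@@H](OCc1ccccc1)C(C)(C)O2 | intermediate
18 | (3R)-3-(benzyloxy)-6-(1,3-dioxolan-2-yl)-2,2-dimethylchroman | C1COC(O1)c1ccc2c(c1)C[C@@H](OCc1ccccc1)C(C)(C)O2 | intermediate
19 | (3R)-3-(benzyloxy)-2,2-dimethylchroman-6-carbaldehyde | O=Cc1ccc2c(c1)C[C@@H](OCc1ccccc1)C(C)(C)O2 | intermediate
20 | [(3R)-3-(benzyloxy)-2,2-dimethylchroman-6-yl]methanol | OCc1ccc2c(c1)C[C@@H](OCc1ccccc1)C(C)(C)O2 | intermediate
21 | (3R)-3-(benzyloxy)-6-(bromomethyl)-2,2-dimethylchroman | BrCc1ccc2c(c1)C[C@@H](OCc1ccccc1)C(C)(C)O2 | intermediate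
22 | 3,4-bis(benzyloxy)benzaldehyde | O=Cc1ccc(OCc2ccccc2)c(OCc2ccccc2)c1 | starting material
23 | (Z)-5-[3,4-bis(benzyloxy)benzylidene]imidazolidine-2,4-dione | O=C1N/C(=C\c2ccc(OCc3ccccc3)c(OCc3ccccc3)c2)C(=O)N1 | intermediate
24 | 3-[3,4-bis(benzyloxy)phenyl]-2-oxopropanoic acid | OC(=O)C(=O)Cc1ccc(OCc2ccccc2)c(OCc2ccccc2)c1 | intermediate
25 | methyl 3-[3,4-bis(benzyloxy)phenyl]-2-oxopropanoate | COC(=O)C(=O)Cc1ccc(OCc2ccccc2)c(OCc2ccccc2)c1 | intermediate
26 | dimethyl 3-[3,4-bis(benzyloxy)phenyl]-2-hydroxy-4-oxopentanedioate (mixture of stereoisomers) | COC(=O)C(O)C(c1ccc(OCc2ccccc2)c(OCc2ccccc2)c1)C(=O)C(=O)OC | intermediate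
27 | methyl 3-[3,4-bis(benzyloxy)phenyl]-4-hydroxy-5-oxo-2,5-dihydrofuran-2-carboxylate (racemic) | COC(=O)C1OC(=O)C(O)=C1c1ccc(OCc2ccccc2)c(OCc2ccccc2)c1 | intermediate
28 | methyl 3-[3,4-bis(benzyloxy)phenyl]-4-methoxy-5-oxo-2,5-dihydrofuran-2-carboxylate (racemic) | COC(=O)C1OC(=O)C(OC)=C1c1ccc(OCc2ccccc2)c(OCc2ccccc2)c1 | intermediate
29 | methyl (2S)-2-{[(3R)-3-(benzyloxy)-2,2-dimethylchroman-6-yl]methyl}-3-[3,4-bis(benzyloxy)phenyl]-4-methoxy-5-oxo-2,5-dihydrofuran-2-carboxylate | COC(=O)[C@@]1(Cc2ccc3c(c2)C[C@@H](OCc2ccccc2)C(C)(C)O3)OC(=O)C(OC)=C1c1ccc(OCc2ccccc2)c(OCc2ccccc2)c1 | intermediate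
30 | methyl (2S)-3-(3,4-dihydroxyphenyl)-2-{[(3R)-3-hydroxy-2,2-dimethylchroman-6-yl]methyl}-4-methoxy-5-oxo-2,5-dihydrofuran-2-carboxylate | COC(=O)[C@@]1(Cc2ccc3c(c2)C[C@@H](O)C(C)(C)O3)OC(=O)C(OC)=C1c1ccc(O)c(O)c1 | target

Total step count: 17.
Longest linear sequence: 11 steps (steps 1, 2, 3, 4, 6, 7, 8, 9, 10, 16, 17).

Steps most likely to fail

1. Step 6 (proposed new method). The aryl anion may be protonated, or may expel chloride to give a second aryne, before it reaches the epoxide. The alkoxide may undergo Payne rearrangement before O-arylation, which would divert the sequence to a dihydrobenzofuran, and the epoxide may open in the 5-exo mode. The fallback makes the same two bonds one after the other with known reactions; it sets out from 12 and comes back to the route at 18, so that steps 7 and 8 are not needed. Commercial 3-bromo-4-chlorobenzaldehyde is converted to its acetal, 2-(3-bromo-4-chlorophenyl)-1,3-dioxolane F1 (ethylene glycol, p-TsOH, toluene, water removal). Bromine–magnesium exchange with i-PrMgCl·LiCl at −15 °C gives [2-chloro-5-(1,3-dioxolan-2-yl)phenyl]magnesium chloride F2. Epoxy alcohol 12, first converted to its chloromagnesium alkoxide with one equivalent of i-PrMgCl at −40 °C, is opened at the epoxide CH2 by F2 under CuI catalysis to give (2R)-1-[2-chloro-5-(1,3-dioxolan-2-yl)phenyl]-3-methylbutane-2,3-diol F3. The secondary hydroxyl is benzylated selectively (one equivalent of NaH, BnBr, THF, 0 °C) to give (3R)-3-(benzyloxy)-4-[2-chloro-5-(1,3-dioxolan-2-yl)phenyl]-2-methylbutan-2-ol F4. Palladium-catalysed intramolecular C–O coupling of the tertiary alcohol with the aryl chloride (Pd(OAc)2, 2-(di-tert-butylphosphino)-1,1'-binaphthyl, Cs2CO3, toluene, 80 °C) then closes the dihydropyran ring and gives 18.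

2. Step 16. Facial selectivity in the ion-paired enolate may be poor, in part because the very reactive para-alkoxybenzyl bromide can alkylate without the catalyst; alkylation at the methoxy-bearing ring carbon or at oxygen may also compete with attack at the ester-bearing carbon. The fallback gives up catalyst control and uses the fixed chroman centre as a resolving handle; it sets out from 21 and 28 and comes back at 29. Alkylation with Cs2CO3 in DMF at 0 °C without chiral catalyst should give 29 together with its epimer at the quaternary carbon, methyl (2R)-2-{[(3R)-3-(benzyloxy)-2,2-dimethylchroman-6-yl]methyl}-3-[3,4-bis(benzyloxy)phenyl]-4-methoxy-5-oxo-2,5-dihydrofuran-2-carboxylate F5. The two are diastereomers and would be separated by chromatography or preparative HPLC, and 29 goes on to step 17.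

3. Step 3. The ortho-chloro aryllithium may lose LiCl (aryne formation) before it is silylated, and the silyl triflate or the organolithium may attack the acetal, so that conversion to the C-silylated carbamate is low. The fallback uses a carbamate without N–H and traps the anion as it forms; it sets out from 1 and comes back at 8. Phenol 1 is carbamoylated (Et2NCOCl, K2CO3, MeCN, reflux) to 3-chloro-4-formylphenyl diethylcarbamate F6, which is acetalised (ethylene glycol, p-TsOH, toluene, water removal) to 3-chloro-4-(1,3-dioxolan-2-yl)phenyl diethylcarbamate F7. LiN(i-Pr)2 is added to F7 and TMSCl in THF at −78 °C (in situ quench) to give 3-chloro-4-(1,3-dioxolan-2-yl)-2-(trimethylsilyl)phenyl diethylcarbamate F8. Reductive cleavage with LiAlH4 in THF at 0 °C then gives phenol 8, which is triflated with PhNTf2 and Et3N to 9.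

Further compounds
F1 | step 6 | 2-(3-bromo-4-chlorophenyl)-1,3-dioxolane | Brc1cc(C2OCCO2)ccc1Cl
F2 | step 6 | [2-chloro-5-(1,3-dioxolan-2-yl)phenyl]magnesium chloride | Cl[Mg]c1cc(C2OCCO2)ccc1Cl
F3 | step 6 | (2R)-1-[2-chloro-5-(1,3-dioxolan-2-yl)phenyl]-3-methylbutane-2,3-diol | CC(C)(O)[C@H](O)Cc1cc(C2OCCO2)ccc1Cl
F4 | step 6 | (3R)-3-(benzyloxy)-4-[2-chloro-5-(1,3-dioxolan-2-yl)phenyl]-2-methylbutan-2-ol | CC(C)(O)[C@H](OCc1ccccc1)Cc1cc(C2OCCO2)ccc1Cl
F5 | step 16 | methyl (2R)-2-{[(3R)-3-(benzyloxy)-2,2-dimethylchroman-6-yl]methyl}-3-[3,4-bis(benzyloxy)phenyl]-4-methoxy-5-oxo-2,5-dihydrofuran-2-carboxylate | COC(=O)[C@]1(Cc2ccc3c(c2)C[C@@H](OCc2ccccc2)C(C)(C)O3)OC(=O)C(OC)=C1c1ccc(OCc2ccccc2)c(OCc2ccccc2)c1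
F6 | step 3 | 3-chloro-4-formylphenyl diethylcarbamate | CCN(CC)C(=O)Oc1ccc(C=O)c(Cl)c1
F7 | step 3 | 3-chloro-4-(1,3-dioxolan-2-yl)phenyl diethylcarbamate | CCN(CC)C(=O)Oc1ccc(C2OCCO2)c(Cl)c1
F8 | step 3 | 3-chloro-4-(1,3-dioxolan-2-yl)-2-(trimethylsilyl)phenyl diethylcarbamate | CCN(CC)C(=O)Oc1ccc(C2OCCO2)c(Cl)c1[Si](C)(C)C
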